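**Proposed total synthesis of glisoflavone (13) by anodic catechol–enaminone coupling with chromone annulation**

## Analysis of the target

Glisoflavone (13) is an isoflavone: a benzo ring A (C4a to C8a) is fused to the 4-pyranone ring C (O1, C2–H, C3, C4=O), and C3 carries ring B through the C3–C1' bond. Ring A has the less common oxygen pattern of a methyl ether at C5 (peri to C4=O) next to a free hydroxyl at C7. Ring B is 1,3,4,5-tetrasubstituted: catechol hydroxyls at C3' and C4', a prenyl group at C5', and C1' para to O4' between the unsubstituted carbons C2' and C6'. There is no stereocenter, no stereogenic alkene (the prenyl alkene bears geminal methyls) and no hindered axis, so the problem is one of chemoselectivity and step economy. The sensitive groups are: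

- the free catechol (oxidation in air and base);
- the o-prenylphenol unit (chroman formation with strong acid, chromene formation with oxidants, an alkene that rules out hydrogenolysis and electrophilic oxidants);
- the C5 methyl ether (the aryl ether most easily cleaved by Lewis acids, so the other oxygens cannot be carried as methyl or benzyl ethers);
- C2 of the pyranone (attack by hydroxide).

The difficulty is to make the C3–C1' bond and ring C while ring B carries its full, unprotected functionality. The feature that invites the key step is this: C1' of ring B is C5 of 3-prenylcatechol 9, the carbon that becomes the unhindered β-position of an enone in o-quinone 10. C3 of ring C is the nucleophilic α-carbon of an o-hydroxyaryl enaminone (3). The two halves therefore have matched polarity once the catechol is oxidized at an anode.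

## Retrosynthetic reasoning

**13 from 12.** Only the O7–CH2 bond of a methoxymethyl ether is cut. The group is needed because the formamide acetal used to make 3 would O-methylate the free para hydroxyl of 1. A methoxymethyl ether survives the amide acetal and the anode, and dilute acid should remove it without touching the prenyl group, the catechol or the C5 methyl ether. It is the only protecting group in the route.

**12 from 3 and 9 (key disconnection).** The C3–C1' bond and the O1–C2 bond are cut together. This divides the target into two halves of similar size, ring A with its three-carbon chain (3) and the complete, unprotected ring B (9). The cut is made here because ring B needs no halide, no boron and no protection: oxidation of 9 to o-quinone 10 makes C5 electrophilic, and the α-carbon of 3 is the matching nucleophile. The forward reaction has to oxidize 9 selectively, join C3 to C1' by Michael addition (giving 11), and close ring C by attack of the ring A hydroxyl with loss of the amine. Cutting only C2 (one-carbon insertion) or only C3–C1' (cross-coupling) would leave the aryl–C3 bond to be made by a longer, protected sequence.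

**3 from 2, and 2 from 1.** C2 of the target is introduced as an aminomethylene carbon on the acetyl methyl group of 2. Ketone 2 comes from 1 by etherification of the non-chelated para hydroxyl, which differs clearly in acidity from the hydrogen-bonded ortho hydroxyl.

**9 from 7 (through 8).** The bond between C5' and the prenyl CH2 is cut by an aromatic Claisen rearrangement. This O-to-C transfer mirrors the effect of an aromatic prenyltransferase. Its regiochemistry is fixed because 7 has only one free ortho carbon, and the allyl inversion turns the 1,1-dimethylallyl ether into the linear prenyl group. Dienone 8 tautomerizes to 9.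

**7 from 6, and 6 from 4 and 5.** The tertiary allyl ether 7 is traced to the propargyl ether 6, made from catechol 4 and the commercial tertiary chloride 5. The alkyne has to be reduced before heating, because 6 itself would cyclize to a chromene.

## Alternatives that were turned down

**Alternative 1:** (textbook) Disconnection of the C3–C1' bond alone. The forward key step is a Suzuki–Miyaura coupling of 3-iodo-5-methoxy-7-(methoxymethoxy)-4H-chromen-4-one A1 with [3,4-bis(methoxymethoxy)-5-(3-methylbut-2-en-1-yl)phenyl]boronic acid A2 under zerovalent palladium catalysis and aqueous carbonate. It was turned down because it forms one bond only. It needs ring C closed beforehand, C3–I and C1'–B installed in separate steps, and both catechol oxygens masked against base and palladium and unmasked afterwards. From 3 and 9 this takes five operations where the chosen key step takes one, and the route grows from seven to ten steps. It is the route most chemists would draw first, and it is kept only as the fallback.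

**Alternative 2:** (biomimetic aryl shift) Oxidative 1,2-aryl migration in chalcone A3, with Tl(NO3)3 (a trivalent thallium salt) or PhI(OAc)2 (a trivalent iodine reagent) in MeOH and HC(OMe)3. This gives β-ketoacetal A4, which acid closes to the isoflavone, a copy of the flavanone-to-isoflavone shift of isoflavone synthase. It was turned down because these electrophilic oxidants attack the trisubstituted prenyl alkene at least as readily as the enone. The prenyl group would have to be introduced after the shift, through a C5' halide or an O4' allyl ether, which requires three phenols on the isoflavone to be told apart. The aldol step also needs every phenol protected, the acid closure removes those groups again, and the thallium is stoichiometric. The count passes eleven steps.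

**Alternative 3:** (deoxybenzoin) Removal of C2 as a one-carbon unit and cleavage of the C4–C4a acyl bond. The forward sequence is Friedel–Crafts or Hoesch acylation of 5-methoxybenzene-1,3-diol A5 with arylacetic acid A6 to deoxybenzoin A7, then one-carbon insertion and ring closure with a formamide acetal or BF3·OEt2/DMF/MsCl. It was turned down for three reasons:

- A5 can be acylated between hydroxyl and methoxyl (wanted) or between the two hydroxyls, which leads to the 5-hydroxy-7-methoxy isomer.
- The Lewis and Brønsted acids of both steps add O4' to the prenyl alkene (chroman) and endanger the C5 methyl ether.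
- A6 needs a one-carbon homologation sequence of its own.

Key step: step 6

Assumption: ketone 1, catechol 4 and chloride 5 are taken as catalogue compounds.

## Route

Step 1
Reactants: 1 1-(2,4-dihydroxy-6-methoxyphenyl)ethan-1-one
Product: 2 1-[2-hydroxy-6-methoxy-4-(methoxymethoxy)phenyl]ethan-1-one
Conditions: MOMCl (1.1 equiv), K2CO3, acetone, 0 °C to rt
Reagents that add atoms: chloromethyl methyl ether (MOMCl), COCCl
Why: Williamson etherification; the C2 hydroxyl is held in a hydrogen bond to the ketone and is far less acidic and nucleophilic than the para C4 hydroxyl, so mono-alkylation at O4 is expected.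

Step 2
Reactants: 2 1-[2-hydroxy-6-methoxy-4-(methoxymethoxy)phenyl]ethan-1-one
Product: 3 (E)-3-(dimethylamino)-1-[2-hydroxy-6-methoxy-4-(methoxymethoxy)phenyl]prop-2-en-1-one
Conditions: Me2NCH(OMe)2 (3 equiv), toluene, 100 °C
Reagents that add atoms: N,N-dimethylformamide dimethyl acetal, COC(OC)N(C)C
Why: Enaminone condensation (aminomethylenation of the acetyl methyl group); the push-pull alkene should form as the E isomer, and the chelated hydroxyl stays free while O4 is shielded from O-methylation by the reagent.

Step 3
Reactants: 4 catechol (benzene-1,2-diol; 3 equiv), 5 3-chloro-3-methylbut-1-yne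
Product: 6 2-[(2-methylbut-3-yn-2-yl)oxy]phenol
Conditions: K2CO3, KI, CuI (cat.), acetone, 56 °C, Ar
Reagents that add atoms: none
Why: Copper-assisted O-alkylation of a phenol with a tertiary propargylic chloride, a standard entry to aryl 1,1-dimethylpropargyl ethers; the excess of 4 limits double alkylation.

Step 4
Reactants: 6 2-[(2-methylbut-3-yn-2-yl)oxy]phenol
Product: 7 2-[(2-methylbut-3-en-2-yl)oxy]phenol
Conditions: H2 (1 atm), 5% Pd/CaCO3 poisoned with Pb(OAc)2 (Lindlar catalyst), quinoline, EtOAc, rt
Reagents that add atoms: none
Why: Lindlar semi-hydrogenation of the terminal alkyne to the terminal alkene; it must precede heating because 6 would cyclize to a chromene.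

Step 5
Reactants: 7 2-[(2-methylbut-3-en-2-yl)oxy]phenol
Product: 9 3-(3-methylbut-2-en-1-yl)benzene-1,2-diol (3-prenylcatechol), via ortho-dienone 8 (not isolated)
Conditions: N,N-diethylaniline, 150 °C, Ar
Reagents that add atoms: none
Why: Aromatic Claisen rearrangement ([3,3]-sigmatropic shift) to the only free ortho carbon, then tautomerization of dienone 8; the allyl inversion converts the 1,1-dimethylallyl ether into the linear prenyl group, and the basic solvent suppresses acid-induced chroman formation.

Step 6
Reactants: 3 (E)-3-(dimethylamino)-1-[2-hydroxy-6-methoxy-4-(methoxymethoxy)phenyl]prop-2-en-1-one, 9 3-(3-methylbut-2-en-1-yl)benzene-1,2-diol (1.3 equiv)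
Product: 12 3-[3,4-dihydroxy-5-(3-methylbut-2-en-1-yl)phenyl]-5-methoxy-7-(methoxymethoxy)-4H-chromen-4-one (7-O-MOM-glisoflavone), via 3-prenyl-o-benzoquinone 10 (not isolated), via α-aryl enaminone 11 (not isolated)
Conditions: undivided cell, graphite anode, Pt cathode, +0.45 V vs Ag/AgCl, 2.1 F per mol of 3, 0.2 M NaOAc/AcOH buffer (pH 5.5)–MeCN 1:1, 15 °C, N2; then AcOH, 50 °C
Reagents that add atoms: none
Why: Proposed new method: anodic two-electron, two-proton oxidation of catechol 9, at a potential at which enaminone 3, the MOM ether and the prenyl alkene are not oxidized, should give o-quinone 10 in low stationary concentration. The nucleophilic α-carbon of the push-pull enaminone 3 adds in a Michael reaction to C5 of 10, and tautomerization of the adduct restores the catechol and gives α-aryl enaminone 11, which forms the C3–C1' bond. The chelated 2-hydroxyl of ring A then adds to the aminomethylene carbon of 11 (6-endo-trig oxa-Michael addition, equivalent to a 6-exo-trig attack on the iminium tautomer) and dimethylamine is eliminated, which closes ring C as the 4-pyranone. The closest known reaction types are the Nenitzescu-type condensation of N,N-dimethyl enaminones with quinones, in which the same C–C Michael addition is followed by O-cyclization with loss of dimethylamine to a benzofuran, and the anodic oxidation of catechols with Michael trapping of the o-quinone by carbon nucleophiles. Regioselectivity for C5 rests on the prenyl group at C3 of 10, which shields and deactivates C4, so that the unhindered β-carbon of the C1 enone is attacked, as is usual for 3-alkyl o-quinones. Because the new bond lies meta and para to the two catechol oxygens, no benzofuran can form and the ring A hydroxyl is the only nucleophile placed to trap the aminomethylene carbon. The acetate buffer keeps liberated dimethylamine protonated and slows base-catalysed tautomerization of 10, and over-oxidation is held back by the excess of 9, the limited charge and the electron-withdrawing chromonyl group of 12. No stereocenter is formed.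

Step 7
Reactants: 12 3-[3,4-dihydroxy-5-(3-methylbut-2-en-1-yl)phenyl]-5-methoxy-7-(methoxymethoxy)-4H-chromen-4-one
Product: 13 glisoflavone, 3-[3,4-dihydroxy-5-(3-methylbut-2-en-1-yl)phenyl]-7-hydroxy-5-methoxy-4H-chromen-4-one
Conditions: HCl (1.25 M in MeOH), THF, 40 °C, Ar
Reagents that add atoms: none
Why: Acid-catalysed cleavage of the methoxymethyl acetal by transacetalization to methanol; dilute acid at moderate temperature should stay below the threshold for chroman formation from the o-prenylphenol and does not touch the C5 methyl ether.

## Compound list

1 | 1-(2,4-dihydroxy-6-methoxyphenyl)ethan-1-one | CC(=O)c1c(O)cc(O)cc1OC | starting material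
2 | 1-[2-hydroxy-6-methoxy-4-(methoxymethoxy)phenyl]ethan-1-one | CC(=O)c1c(O)cc(OCOC)cc1OC | intermediate
3 | (E)-3-(dimethylamino)-1-[2-hydroxy-6-methoxy-4-(methoxymethoxy)phenyl]prop-2-en-1-one | CN(C)/C=C/C(=O)c1c(O)cc(OCOC)cc1OC | intermediate
4 | catechol (benzene-1,2-diol) | Oc1ccccc1O | starting material
5 | 3-chloro-3-methylbut-1-yne | CC(C)(Cl)C#C | starting material
6 | 2-[(2-methylbut-3-yn-2-yl)oxy]phenol | CC(C)(C#C)Oc1ccccc1O | intermediate
7 | 2-[(2-methylbut-3-en-2-yl)oxy]phenol | CC(C)(C=C)Oc1ccccc1O | intermediate
8 | 2-hydroxy-6-(3-methylbut-2-en-1-yl)cyclohexa-2,4-dien-1-one (ortho-dienone, racemic, not isolated) | CC(C)=CCC1C=CC=C(O)C1=O | intermediate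
9 | 3-(3-methylbut-2-en-1-yl)benzene-1,2-diol (3-prenylcatechol) | CC(C)=CCc1cccc(O)c1O | intermediate
10 | 3-(3-methylbut-2-en-1-yl)cyclohexa-3,5-diene-1,2-dione (3-prenyl-o-benzoquinone, not isolated) | CC(C)=CCC1=CC=CC(=O)C1=O | intermediate
11 | (E)-2-[3,4-dihydroxy-5-(3-methylbut-2-en-1-yl)phenyl]-3-(dimethylamino)-1-[2-hydroxy-6-methoxy-4-(methoxymethoxy)phenyl]prop-2-en-1-one (α-aryl enaminone, not isolated; the geometry is of no consequence for the ring closure) | CN(C)/C=C(\c1cc(O)c(O)c(CC=C(C)C)c1)C(=O)c1c(O)cc(OCOC)cc1OC | intermediate
12 | 3-[3,4-dihydroxy-5-(3-methylbut-2-en-1-yl)phenyl]-5-methoxy-7-(methoxymethoxy)-4H-chromen-4-one | COCOc1cc(OC)c2c(c1)occ(-c1cc(O)c(O)c(CC=C(C)C)c1)c2=O | intermediate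
13 | glisoflavone, 3-[3,4-dihydroxy-5-(3-methylbut-2-en-1-yl)phenyl]-7-hydroxy-5-methoxy-4H-chromen-4-one | COc1cc(O)cc2occ(-c3cc(O)c(O)c(CC=C(C)C)c3)c(=O)c12 | target

## Step count and risk

Total step count: 7. Longest linear sequence: 5 steps (steps 3, 4, 5, 6 and 7, from 4 and 5 to 13). The ring A branch (1 to 3) contributes 2 steps before the convergence in step 6.

**Step 6 (key step, proposed new method).** Four processes could divert it:

- tautomerization of o-quinone 10 through its benzylic and allylic CH2 to a quinone methide, which would close to a chromene by oxa-6π electrocyclization before the enaminone adds;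
- cycloaddition of the quinone dione unit across the enaminone alkene, or attack of the quinone by the electron-rich ring A carbons, in place of Michael addition of the α-carbon;
- hydrolysis or premature ring closure of 3 in the buffer to a chromone without a C3 substituent;
- further oxidation of the catechol of 12.

The fallback uses known chemistry, sets out from 3 and 9 and comes back at 13. Iodocyclization of 3 (I2, pyridine, CHCl3, rt) should give 3-iodo-5-methoxy-7-(methoxymethoxy)-4H-chromen-4-one F1 (the same compound as A1). Catechol 9 is protected with MOMCl and NaH in DMF as 1,2-bis(methoxymethoxy)-3-(3-methylbut-2-en-1-yl)benzene F2. Sterically controlled C–H borylation of F2 (B2pin2, [Ir(OMe)(cod)]2, 4,4'-di-tert-butyl-2,2'-bipyridine, THF, 60 °C) at the only C–H without an ortho substituent should give 2-[3,4-bis(methoxymethoxy)-5-(3-methylbut-2-en-1-yl)phenyl]-4,4,5,5-tetramethyl-1,3,2-dioxaborolane F3. Suzuki–Miyaura coupling of F1 with F3 (Pd(dppf)Cl2, K2CO3, dioxane–H2O, 80 °C) should give 3-[3,4-bis(methoxymethoxy)-5-(3-methylbut-2-en-1-yl)phenyl]-5-methoxy-7-(methoxymethoxy)-4H-chromen-4-one F4. HCl in MeOH as in step 7 then removes all three MOM groups and gives 13.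

**Step 5 (Claisen rearrangement).** The tertiary allyl–oxygen bond may break heterolytically (loss of the five-carbon unit, or a 1,3-shift to the O-prenyl ether). Migration through the hydroxyl-bearing ortho carbon followed by a Cope shift would place the prenyl group para, and the product may cyclize thermally to a chroman. The fallback sets out from 4 and comes back at 9. It moves the sigmatropic step to a primary allyl ether, which cannot ionize, and builds the trisubstituted alkene afterwards. O-Allylation of 4 (allyl bromide, K2CO3, acetone) should give 2-(prop-2-en-1-yloxy)phenol F5. Claisen rearrangement (neat, 190 °C) should give 3-(prop-2-en-1-yl)benzene-1,2-diol F6. Cross-metathesis with 2-methylbut-2-ene (second-generation Grubbs catalyst RuCl2(=CHPh)(H2IMes)(PCy3), CH2Cl2, 40 °C) should give 9.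

**Step 7 (MOM removal).** Acid may add O4' to the protonated prenyl alkene (chroman formation) or hydrate the alkene while the acetal is cleaved. The fallback sets out from 1 and comes back at 13. It replaces the acid-labile group by an allyl ether that is removed under neutral conditions. Allylation of 1 (allyl bromide, K2CO3, acetone) should give 1-[2-hydroxy-6-methoxy-4-(prop-2-en-1-yloxy)phenyl]ethan-1-one F7. Condensation with Me2NCH(OMe)2 should give (E)-3-(dimethylamino)-1-[2-hydroxy-6-methoxy-4-(prop-2-en-1-yloxy)phenyl]prop-2-en-1-one F8. Anodic coupling with 9 under the conditions of step 6 (the terminal alkene is inert at that potential) should give 3-[3,4-dihydroxy-5-(3-methylbut-2-en-1-yl)phenyl]-5-methoxy-7-(prop-2-en-1-yloxy)-4H-chromen-4-one F9. Transfer of the allyl group to morpholine with Pd(PPh3)4 in THF at rt should give 13.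

**Step 3 (O-propargylation).** Double alkylation of catechol and base-induced elimination of the tertiary chloride to a volatile enyne may outrun substitution. The fallback sets out from 4 and comes back at 7, so that step 4 is not needed. 2-Methylbut-3-en-2-ol is converted with n-BuLi and Boc2O in THF into tert-butyl (2-methylbut-3-en-2-yl) carbonate F10. Excess 4 is then O-alkylated with F10 through a π-allylpalladium intermediate at its more substituted terminus (Pd(PPh3)4, THF, 0 °C) to give 7 directly.

## Further compounds

F1 | step 6 | 3-iodo-5-methoxy-7-(methoxymethoxy)-4H-chromen-4-one | COCOc1cc(OC)c2c(c1)occ(I)c2=O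
F2 | step 6 | 1,2-bis(methoxymethoxy)-3-(3-methylbut-2-en-1-yl)benzene | COCOc1cccc(CC=C(C)C)c1OCOC
F3 | step 6 | 2-[3,4-bis(methoxymethoxy)-5-(3-methylbut-2-en-1-yl)phenyl]-4,4,5,5-tetramethyl-1,3,2-dioxaborolane | COCOc1cc(B2OC(C)(C)C(C)(C)O2)cc(CC=C(C)C)c1OCOC
F4 | step 6 | 3-[3,4-bis(methoxymethoxy)-5-(3-methylbut-2-en-1-yl)phenyl]-5-methoxy-7-(methoxymethoxy)-4H-chromen-4-one | COCOc1cc(OC)c2c(c1)occ(-c1cc(OCOC)c(OCOC)c(CC=C(C)C)c1)c2=O
F5 | step 5 | 2-(prop-2-en-1-yloxy)phenol | C=CCOc1ccccc1O
F6 | step 5 | 3-(prop-2-en-1-yl)benzene-1,2-diol | C=CCc1cccc(O)c1O
F7 | step 7 | 1-[2-hydroxy-6-methoxy-4-(prop-2-en-1-yloxy)phenyl]ethan-1-one | CC(=O)c1c(O)cc(OCC=C)cc1OC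
F8 | step 7 | (E)-3-(dimethylamino)-1-[2-hydroxy-6-methoxy-4-(prop-2-en-1-yloxy)phenyl]prop-2-en-1-one | CN(C)/C=C/C(=O)c1c(O)cc(OCC=C)cc1OC
F9 | step 7 | 3-[3,4-dihydroxy-5-(3-methylbut-2-en-1-yl)phenyl]-5-methoxy-7-(prop-2-en-1-yloxy)-4H-chromen-4-one | C=CCOc1cc(OC)c2c(c1)occ(-c1cc(O)c(O)c(CC=C(C)C)c1)c2=O
F10 | step 3 | tert-butyl (2-methylbut-3-en-2-yl) carbonate | CC(C)(C)OC(=O)OC(C)(C)C=C
A1 | alternative 1 | 3-iodo-5-methoxy-7-(methoxymethoxy)-4H-chromen-4-one | COCOc1cc(OC)c2c(c1)occ(I)c2=O
A2 | alternative 1 | [3,4-bis(methoxymethoxy)-5-(3-methylbut-2-en-1-yl)phenyl]boronic acid | COCOc1cc(B(O)O)cc(CC=C(C)C)c1OCOC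
A3 | alternative 2 | (E)-3-[3,4-bis(methoxymethoxy)-5-(3-methylbut-2-en-1-yl)phenyl]-1-[2-hydroxy-6-methoxy-4-(methoxymethoxy)phenyl]prop-2-en-1-one | COCOc1cc(O)c(C(=O)/C=C/c2cc(OCOC)c(OCOC)c(CC=C(C)C)c2)c(OC)c1
A4 | alternative 2 | 2-[3,4-bis(methoxymethoxy)-5-(3-methylbut-2-en-1-yl)phenyl]-1-[2-hydroxy-6-methoxy-4-(methoxymethoxy)phenyl]-3,3-dimethoxypropan-1-one (racemic) | COCOc1cc(O)c(C(=O)C(c2cc(OCOC)c(OCOC)c(CC=C(C)C)c2)C(OC)OC)c(OC)c1
A5 | alternative 3 | 5-methoxybenzene-1,3-diol | COc1cc(O)cc(O)c1
A6 | alternative 3 | 2-[3,4-dihydroxy-5-(3-methylbut-2-en-1-yl)phenyl]acetic acid | OC(=O)Cc1cc(O)c(O)c(CC=C(C)C)c1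
A7 | alternative 3 | 1-(2,4-dihydroxy-6-methoxyphenyl)-2-[3,4-dihydroxy-5-(3-methylbut-2-en-1-yl)phenyl]ethan-1-one | COc1cc(O)cc(O)c1C(=O)Cc1cc(O)c(O)c(CC=C(C)C)c1
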